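**Retrosynthetic overview**
1. The (2S)-flavanone is traced back, through desilylation and a ligand-controlled copper hydride 1,4-reduction, to the corresponding flavone; the C2=C3 double bond is a temporary oxidation level and C2 is the last centre to be set.
2. The flavone is cut in ring C at O1–C2 and at C4–C4a (and at C3–C4) into three components joined in one operation: a 4-iodo-2,6-diprenylresorcinol (ring A with O1), carbon monoxide (C4) and 4-ethynylanisole (C2, C3 and ring B).
3. Enabling feature: on ring A the phenolic oxygen O1 (on C8a) and the acyl-bearing carbon C4a are ortho neighbours, and in ring C O1 stands β to the C4 carbonyl. Ring C is therefore an ortho-hydroxyaryl ketone joined to an aryl-alkyne two-carbon unit, the ortho-iodophenol/CO/alkyne retron at the flavone level.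
4. Ring A is bought as resorcinol and dressed by three successive directed ortho-metalations of its bis-MOM ether (C8 prenyl, C6 prenyl, C4a iodide); ring B is bought.
5. Ring order: ring A (given) → ring C (step 6, the only ring closure) → C2 configuration (step 8).

Key step: step 6

Remark: C2 is read as S from the SMILES (natural flavanone series); the sense of induction in step 8 is assigned by analogy, and the antipodal ligand (also commercial) is used if a test run shows the opposite sense. Prenyl = 3-methylbut-2-en-1-yl, MOM = methoxymethyl, TBS = tert-butyldimethylsilyl.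

**Step 1**
Reactants: 1 resorcinol; 2 chloromethyl methyl ether
Product: 3 1,3-bis(methoxymethoxy)benzene
Conditions: NaH, DMF, 0 °C; then 2, 0 °C → rt
Reagents that add atoms: chloromethyl methyl ether, COCCl
Why: Williamson-type O-alkylation of the bis-phenoxide should install two MOM ethers, which serve as the directing groups for all three ring metalations that follow.

**Step 2**
Reactants: 3 1,3-bis(methoxymethoxy)benzene; 4 prenyl bromide
Product: 5 1,3-bis(methoxymethoxy)-2-(3-methylbut-2-en-1-yl)benzene
Conditions: n-BuLi, THF, 0 °C → rt; CuI (10 mol %), then 4, −78 °C → rt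
Reagents that add atoms: prenyl bromide, CC(C)=CCBr
Why: Directed ortho-metalation should remove the C2 hydrogen flanked by both MOM ethers (cooperative direction), and CuI-catalysed SN2 allylation of the aryllithium should give the linear prenyl arene.

**Step 3**
Reactants: 5 1,3-bis(methoxymethoxy)-2-(3-methylbut-2-en-1-yl)benzene; 4 prenyl bromide
Product: 6 1,3-bis(methoxymethoxy)-2,4-bis(3-methylbut-2-en-1-yl)benzene
Conditions: n-BuLi, TMEDA, Et2O, 0 °C; CuI (10 mol %), then 4, −78 °C → rt
Reagents that add atoms: prenyl bromide, CC(C)=CCBr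
Why: A second directed ortho-metalation should occur at C4 (equivalent to C6 by symmetry, the only kind of ring position still ortho to a MOM ether), followed by the same CuI-catalysed SN2 prenylation.

**Step 4**
Reactants: 6 1,3-bis(methoxymethoxy)-2,4-bis(3-methylbut-2-en-1-yl)benzene; 7 iodine
Product: 8 1-iodo-2,4-bis(methoxymethoxy)-3,5-bis(3-methylbut-2-en-1-yl)benzene
Conditions: n-BuLi, TMEDA, Et2O, −20 → 0 °C; then I2, THF, −78 °C; aq. Na2S2O3
Reagents that add atoms: iodine, II
Why: A third directed ortho-metalation should take the last hydrogen ortho to a MOM ether (C5 has no directing neighbour), and iodinolysis of the aryllithium at low temperature places iodine where electrophilic iodination could not without attacking the prenyl alkenes.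

**Step 5**
Reactants: 8 1-iodo-2,4-bis(methoxymethoxy)-3,5-bis(3-methylbut-2-en-1-yl)benzene
Product: 9 4-iodo-2,6-bis(3-methylbut-2-en-1-yl)benzene-1,3-diol
Conditions: HCl (1.25 M in MeOH), 0 °C → rt
Reagents that add atoms: none
Why: Acid-catalysed transacetalisation of the MOM ethers to methanol should free both phenols, with dilute acid and low temperature chosen to keep the ortho-prenyl phenols from closing to chromans.

**Step 6**
Reactants: 9 4-iodo-2,6-bis(3-methylbut-2-en-1-yl)benzene-1,3-diol; 10 4-ethynylanisole; 11 carbon monoxide; 12 diethylamine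
Product: 15 7-hydroxy-2-(4-methoxyphenyl)-6,8-bis(3-methylbut-2-en-1-yl)-4H-chromen-4-one, via ynone 13 (not isolated), via enaminone 14 (not isolated)
Conditions: PdCl2(dppf) (5 mol %), CO (20 bar), Et2NH, 120 °C
Reagents that add atoms: 4-ethynylanisole, COc1ccc(C#C)cc1; carbon monoxide, [C-]#[O+]
Why: Zerovalent palladium (formed in situ from the divalent palladium precatalyst PdCl2(dppf)) should add oxidatively to the C–I bond of 9, CO should insert to give an aroyl–palladium species (this makes the ring A–carbonyl bond C4a–C4), and amine-assisted coupling with alkyne 10 followed by reductive elimination should give ynone 13; Et2NH then adds to 13 to give enaminone 14, whose ortho phenol oxygen attacks the amine-bearing β-carbon and expels Et2NH, closing ring C through the O1–C2 bond. The closest known reaction type is the palladium-catalysed carbonylative Sonogashira annulation of ortho-iodophenols with terminal alkynes and CO to flavones, a three-component coupling. Ring C closes by a 6-endo-trig addition–elimination on 14 (formally a 6-endo-dig oxa-Michael addition to 13). No stereocentre is formed, because C2 stays sp2 until step 8. The step needs CO insertion to outrun direct alkynylation (which would lead to a benzofuran), acetylide to outrun amine at the aroyl–palladium stage, and six- over five-membered closure (flavone, not aurone); CO pressure on an electron-rich aryl–palladium, the acidic terminal alkyne and the secondary amine (the enaminone can only close at its β-carbon) should secure these. In the substrate only the C8a hydroxyl is ortho to the new ketone (the C7 hydroxyl is para and cannot cyclise), and both prenyl groups are trisubstituted alkenes meta to the palladated carbon, so they should not take part.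

**Step 7**
Reactants: 15 7-hydroxy-2-(4-methoxyphenyl)-6,8-bis(3-methylbut-2-en-1-yl)-4H-chromen-4-one; 16 tert-butyldimethylsilyl chloride
Product: 17 7-[(tert-butyldimethylsilyl)oxy]-2-(4-methoxyphenyl)-6,8-bis(3-methylbut-2-en-1-yl)-4H-chromen-4-one
Conditions: TBSCl, imidazole, DMF, rt → 40 °C
Reagents that add atoms: tert-butyldimethylsilyl chloride, CC(C)(C)[Si](C)(C)Cl
Why: Silylation of the single, acidic C7 phenol should prevent phenoxide formation, which would turn the enone into a vinylogous carboxylate and shut down hydride addition in step 8.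

**Step 8**
Reactants: 17 7-[(tert-butyldimethylsilyl)oxy]-2-(4-methoxyphenyl)-6,8-bis(3-methylbut-2-en-1-yl)-4H-chromen-4-one; 18 diethoxymethylsilane
Product: 20 (2S)-7-[(tert-butyldimethylsilyl)oxy]-2-(4-methoxyphenyl)-6,8-bis(3-methylbut-2-en-1-yl)-2,3-dihydro-4H-chromen-4-one, via silyl enol ether 19 (not isolated)
Conditions: Cu(OAc)2 (5 mol %), (S)-DTBM-SEGPHOS (5.5 mol %), (EtO)2MeSiH, toluene, 0 °C → rt; then AcOH, THF/H2O, rt
Reagents that add atoms: none
Why: In this copper hydride-catalysed asymmetric conjugate reduction (a reaction type established for β,β-disubstituted cyclic enones and 2-substituted chromones) the DTBM-SEGPHOS-ligated CuH should deliver hydride to the Re face of C2 under ligand control to set 2S, the copper enolate is silylated to enol ether 19 (which can neither expel O1 nor be reduced at C4), mild acid hydrolysis gives the ketone, and the isolated trisubstituted prenyl alkenes are not hydrocuprated.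

**Step 9**
Reactants: 20 (2S)-7-[(tert-butyldimethylsilyl)oxy]-2-(4-methoxyphenyl)-6,8-bis(3-methylbut-2-en-1-yl)-2,3-dihydro-4H-chromen-4-one
Product: 21 (2S)-7-hydroxy-2-(4-methoxyphenyl)-6,8-bis(3-methylbut-2-en-1-yl)-2,3-dihydro-4H-chromen-4-one (the target flavanone)
Conditions: TBAF, AcOH, THF, 0 °C
Reagents that add atoms: none
Why: Fluoride-mediated cleavage of the aryl silyl ether, buffered with acetic acid, should free the C7 phenol without base-induced retro-oxa-Michael opening of ring C (which would racemise C2) and without acid that could cyclise the prenyl groups.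

**Compound list**
1 | resorcinol (benzene-1,3-diol) | Oc1cccc(O)c1 | starting material
2 | chloromethyl methyl ether | COCCl | starting material
3 | 1,3-bis(methoxymethoxy)benzene | COCOc1cccc(OCOC)c1 | intermediate
4 | prenyl bromide (1-bromo-3-methylbut-2-ene) | CC(C)=CCBr | starting material
5 | 1,3-bis(methoxymethoxy)-2-(3-methylbut-2-en-1-yl)benzene | COCOc1cccc(OCOC)c1CC=C(C)C | intermediate
6 | 1,3-bis(methoxymethoxy)-2,4-bis(3-methylbut-2-en-1-yl)benzene | COCOc1ccc(CC=C(C)C)c(OCOC)c1CC=C(C)C | intermediate
7 | iodine | II | starting material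
8 | 1-iodo-2,4-bis(methoxymethoxy)-3,5-bis(3-methylbut-2-en-1-yl)benzene | COCOc1c(I)cc(CC=C(C)C)c(OCOC)c1CC=C(C)C | intermediate
9 | 4-iodo-2,6-bis(3-methylbut-2-en-1-yl)benzene-1,3-diol | Oc1c(I)cc(CC=C(C)C)c(O)c1CC=C(C)C | intermediate
10 | 4-ethynylanisole (1-ethynyl-4-methoxybenzene) | COc1ccc(C#C)cc1 | starting material
11 | carbon monoxide | [C-]#[O+] | starting material
12 | diethylamine | CCNCC | starting material
13 | 1-[2,4-dihydroxy-3,5-bis(3-methylbut-2-en-1-yl)phenyl]-3-(4-methoxyphenyl)prop-2-yn-1-one (ynone) | COc1ccc(C#CC(=O)c2cc(CC=C(C)C)c(O)c(CC=C(C)C)c2O)cc1 | intermediate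
14 | 3-(diethylamino)-1-[2,4-dihydroxy-3,5-bis(3-methylbut-2-en-1-yl)phenyl]-3-(4-methoxyphenyl)prop-2-en-1-one (enaminone, alkene geometry not defined) | CCN(CC)C(=CC(=O)c1cc(CC=C(C)C)c(O)c(CC=C(C)C)c1O)c1ccc(OC)cc1 | intermediate
15 | 7-hydroxy-2-(4-methoxyphenyl)-6,8-bis(3-methylbut-2-en-1-yl)-4H-chromen-4-one | COc1ccc(-c2cc(=O)c3cc(CC=C(C)C)c(O)c(CC=C(C)C)c3o2)cc1 | intermediate
16 | tert-butyldimethylsilyl chloride | CC(C)(C)[Si](C)(C)Cl | starting material
17 | 7-[(tert-butyldimethylsilyl)oxy]-2-(4-methoxyphenyl)-6,8-bis(3-methylbut-2-en-1-yl)-4H-chromen-4-one | COc1ccc(-c2cc(=O)c3cc(CC=C(C)C)c(O[Si](C)(C)C(C)(C)C)c(CC=C(C)C)c3o2)cc1 | intermediate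
18 | diethoxymethylsilane | CCO[SiH](C)OCC | starting material
19 | (2S)-7-[(tert-butyldimethylsilyl)oxy]-4-{[diethoxy(methyl)silyl]oxy}-2-(4-methoxyphenyl)-6,8-bis(3-methylbut-2-en-1-yl)-2H-chromene (silyl enol ether) | COc1ccc([C@@H]2C=C(O[Si](C)(OCC)OCC)c3cc(CC=C(C)C)c(O[Si](C)(C)C(C)(C)C)c(CC=C(C)C)c3O2)cc1 | intermediate
20 | (2S)-7-[(tert-butyldimethylsilyl)oxy]-2-(4-methoxyphenyl)-6,8-bis(3-methylbut-2-en-1-yl)-2,3-dihydro-4H-chromen-4-one | COc1ccc([C@@H]2CC(=O)c3cc(CC=C(C)C)c(O[Si](C)(C)C(C)(C)C)c(CC=C(C)C)c3O2)cc1 | intermediate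
21 | (2S)-7-hydroxy-2-(4-methoxyphenyl)-6,8-bis(3-methylbut-2-en-1-yl)-2,3-dihydro-4H-chromen-4-one (the target flavanone) | COc1ccc([C@@H]2CC(=O)c3cc(CC=C(C)C)c(O)c(CC=C(C)C)c3O2)cc1 | target

**Step count and risks**
Total steps: 9. Longest linear sequence: 9 steps (resorcinol 1 to target 21).

Steps most likely to fail:

1. Step 8. The doubly donor-substituted β-aryl-β-aryloxy enone may take up hydride slowly or with poor facial discrimination, and the copper enolate may expel the O1 phenoxide before silylation, so that ring C opens and re-closes without control. The fallback replaces reduction of a flavone by asymmetric conjugate arylation of a chromone, and sets out from 8. Iodine–lithium exchange (n-BuLi, THF, −78 °C) and acylation with N-methoxy-N-methylacetamide should give 1-[2,4-bis(methoxymethoxy)-3,5-bis(3-methylbut-2-en-1-yl)phenyl]ethan-1-one F1. Condensation with DMF dimethyl acetal (neat, 100 °C) should give (E)-1-[2,4-bis(methoxymethoxy)-3,5-bis(3-methylbut-2-en-1-yl)phenyl]-3-(dimethylamino)prop-2-en-1-one F2. HCl in MeOH should cleave both MOM ethers and close the pyranone to 7-hydroxy-6,8-bis(3-methylbut-2-en-1-yl)-4H-chromen-4-one F3. Silylation (TBSCl, imidazole, DMF) should give 7-[(tert-butyldimethylsilyl)oxy]-6,8-bis(3-methylbut-2-en-1-yl)-4H-chromen-4-one F4. Enantioselective 1,4-addition of 4-methoxyphenylboronic acid (Pd(OCOCF3)2, t-BuPyOx ligand enantiomer chosen for the 2S product, NH4PF6, H2O, ClCH2CH2Cl, 60 °C) then comes back to the route at 20.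

2. Step 6. The aroyl–palladium species may be captured by diethylamine (amide formation), alkynylation may precede CO insertion and lead to a benzofuran, or the ynone may close in the five-membered sense to an aurone; oxidative addition into the very electron-rich iodophenol may also be slow. The fallback builds the same ynone stepwise by carbonyl addition, and sets out from 8. Iodine–lithium exchange (n-BuLi, THF, −78 °C) and a DMF quench should give 2,4-bis(methoxymethoxy)-3,5-bis(3-methylbut-2-en-1-yl)benzaldehyde F5. Addition of the lithium acetylide of 10 (n-BuLi, THF, −78 °C) should give racemic 1-[2,4-bis(methoxymethoxy)-3,5-bis(3-methylbut-2-en-1-yl)phenyl]-3-(4-methoxyphenyl)prop-2-yn-1-ol F6. MnO2 oxidation should give 1-[2,4-bis(methoxymethoxy)-3,5-bis(3-methylbut-2-en-1-yl)phenyl]-3-(4-methoxyphenyl)prop-2-yn-1-one F7. HCl in MeOH should remove both MOM groups to give ynone 13 (which may already close in part), and diethylamine in ethanol should complete the 6-endo closure through enaminone 14, coming back to the route at 15.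

3. Step 4. Deprotonation may occur at the doubly activated benzylic–allylic CH2 groups of the two prenyl chains instead of at the ring, and iodine may add to the prenyl double bonds. The fallback introduces the prenyl groups last by cross-coupling, and sets out from 1. Mono-iodination (ICl, Et2O) should give 4-iodobenzene-1,3-diol F8. The same carbonylative annulation with 10 and 11 (PdCl2(dppf), CO, Et2NH) should give 7-hydroxy-2-(4-methoxyphenyl)-4H-chromen-4-one F9. Twofold iodination ortho to the phenol (NIS, DMF) should give 7-hydroxy-6,8-diiodo-2-(4-methoxyphenyl)-4H-chromen-4-one F10. Twofold Stille coupling with tributyl(3-methylbut-2-en-1-yl)stannane (Pd(PPh3)4, DMF, 90 °C) comes back to the route at 15.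

**Further compounds**
F1 | step 8 | 1-[2,4-bis(methoxymethoxy)-3,5-bis(3-methylbut-2-en-1-yl)phenyl]ethan-1-one | CC(=O)c1cc(CC=C(C)C)c(OCOC)c(CC=C(C)C)c1OCOC
F2 | step 8 | (E)-1-[2,4-bis(methoxymethoxy)-3,5-bis(3-methylbut-2-en-1-yl)phenyl]-3-(dimethylamino)prop-2-en-1-one | CN(C)/C=C/C(=O)c1cc(CC=C(C)C)c(OCOC)c(CC=C(C)C)c1OCOC
F3 | step 8 | 7-hydroxy-6,8-bis(3-methylbut-2-en-1-yl)-4H-chromen-4-one | O=c1ccoc2c(CC=C(C)C)c(O)c(CC=C(C)C)cc12
F4 | step 8 | 7-[(tert-butyldimethylsilyl)oxy]-6,8-bis(3-methylbut-2-en-1-yl)-4H-chromen-4-one | O=c1ccoc2c(CC=C(C)C)c(O[Si](C)(C)C(C)(C)C)c(CC=C(C)C)cc12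
F5 | step 6 | 2,4-bis(methoxymethoxy)-3,5-bis(3-methylbut-2-en-1-yl)benzaldehyde | O=Cc1cc(CC=C(C)C)c(OCOC)c(CC=C(C)C)c1OCOC
F6 | step 6 | 1-[2,4-bis(methoxymethoxy)-3,5-bis(3-methylbut-2-en-1-yl)phenyl]-3-(4-methoxyphenyl)prop-2-yn-1-ol (racemic) | COc1ccc(C#CC(O)c2cc(CC=C(C)C)c(OCOC)c(CC=C(C)C)c2OCOC)cc1
F7 | step 6 | 1-[2,4-bis(methoxymethoxy)-3,5-bis(3-methylbut-2-en-1-yl)phenyl]-3-(4-methoxyphenyl)prop-2-yn-1-one | COc1ccc(C#CC(=O)c2cc(CC=C(C)C)c(OCOC)c(CC=C(C)C)c2OCOC)cc1
F8 | step 4 | 4-iodobenzene-1,3-diol | Oc1ccc(I)c(O)c1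
F9 | step 4 | 7-hydroxy-2-(4-methoxyphenyl)-4H-chromen-4-one | COc1ccc(-c2cc(=O)c3ccc(O)cc3o2)cc1
F10 | step 4 | 7-hydroxy-6,8-diiodo-2-(4-methoxyphenyl)-4H-chromen-4-one | COc1ccc(-c2cc(=O)c3cc(I)c(O)c(I)c3o2)cc1
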